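A minute is a poor clock for this flask; the better clock is the half-life of J, and what is worth watching is how many of those pass before D turns over.

- alder: J 20 mM; L 45 mM; run made earlier
- flask: J 20 mM; L 30.0 mM; time 20 min

alder run (percent of the J charged)

| time / min | D / % | J / % |
|---|---|---|
| 0.333 | 22.5 | 71.1 |
| 1.00 | 33.1 | 40.5 |
| 2.00 | 30.1 | 23.3 |
| 3.00 | 26.1 | 17.1 |
| 4.00 | 21.7 | 13.9 |

(each reading ± 0.5 percentage points)



- the moment within 20 min at which there is most D
- the amount of D, in percent of the J charged, at that time

What clock can be read from the alder run? Its first reading has J at 71.1% after 0.333 min. If J falls first order with c(L) held at its charge, a pseudo-first-order view, J halves in 0.677 min.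

How does that carry to the flask? I take the rate as proportional to c(L), so the half-life stretches as the charge shrinks, from 45 mM to 30.0 mM. This gives the half-life of J at the charge of L in the flask, 1.02 min.

Where does D stand highest? The highest alder reading comes at 1.00 min, which is 1.48 half-lives, so I commit to 1.50 min in the flask. The readings beside it lie at 0.333 min and 2.00 min, so this count is coarse.

Can the count run on to the end? Not safely: from 1.00 min to 4.00 min the alder J halves in 1.94 min, slower than at the start.

And the height? The count gives none, so I keep the alder reading of 33.1% as a first guess.

The forecast gives 2.2 min and 33%, holding that “That yield depends only on the ratio”; its time is later than mine.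

The flask gives most D at 1.29 min, with 24.8%.

    J + L ⇌ D (K = 45.0 M⁻¹, k = 0.390 M⁻¹ s⁻¹)
    J + D → Q (k = 0.800 M⁻¹ s⁻¹)

That peak in the flask stands at 1.26 reckoned half-lives against 1.48 for the highest alder reading, so it came earlier than my count. The highest D of the alder run up to its last reading, without the scatter, is 33.6%, and it becomes 24.8% when its amount of L is changed to that of the flask. In the neighbouring flask with 7.5 mM of L, the same clock, with c(L) held at its charge, gives 4.06 min, so 20 min counts 4.93 half-lives and reckons J down to 3.29%. That neighbour reaches 7.11% of D at best and ends with J at 35.0% and L at 12.1% of its charge.

All runs are calculated for an exercise; the scatter is artificial.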